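**Plan**
Numbering: ring atoms C1–C10 (C1=C2, C3=C4). C4 carries C18O2Me, C5 carries =C19H–OAc, C8 is CHMe, and C9 carries Me and CH2CH2-3-furyl.
Enabling feature: C19 is an exocyclic, oxygen-bearing one-carbon branch on ring atom C5, next to ring CH2 C6. The enol acetate is therefore the H−/Ac+ adduct of the ketene O=C19=C5(C4)(C6), which is the retron of a Wolff 1,2-shift. Moving C6 back onto C19 gives an eleven-membered α-diazo ketone in which C19 is a ring member and C19–C6 is a temporary bond.
Retrosynthetic cuts, in order: O–Ac and C19–H; C5–C6 (retro-Wolff); C1=C2 (metathesis); C3=C4 (HWE); C6–C7 (enolate alkylation); C8–C9 (Ireland–Claisen).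
Forward order: furan-bearing chain C7–C10/C1, union with a C6–C19–C5–C4 keto phosphonate, dienoate, eleven-membered ring, diazo transfer, contraction to the ten-membered ring.
Stereochemistry: C8/C9 come from one chair [3,3] shift of a chiral boron ketene acetal, C3=C4 from the HWE reaction, C1=C2 from kinetically Z-selective metathesis, and C5=C19 from in-plane hydride capture of the ketene on the C6 side.

Key step: step 16

Assumption: the (S,S)-diazaborolidine is taken to give the (2S,3R)-acid 13; if the sense of induction is the opposite, the equally accessible (R,R)-controller is used.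

Step 1
Reactants: 1 1-(trimethylsilyl)propyne; 2 3-(bromomethyl)furan
Product: 4 [4-(furan-3-yl)but-1-yn-1-yl]trimethylsilane, via 3-lithio-1-(trimethylsilyl)propyne 3 (not isolated)
Conditions: n-BuLi, THF, −78 °C; then 2, −78 °C to rt
Reagents that add atoms: none
Why: Propargylic lithiation followed by SN2 alkylation with the reactive furylmethyl bromide; the silyl group blocks the acetylenic terminus and favours the propargylic over the allenic product.

Step 2
Reactants: 4 [4-(furan-3-yl)but-1-yn-1-yl]trimethylsilane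
Product: 5 3-(but-3-yn-1-yl)furan
Conditions: K2CO3 (cat.), MeOH, rt
Reagents that add atoms: none
Why: Methoxide-induced protodesilylation of an alkynylsilane, to which the furan is inert.

Step 3
Reactants: 5 3-(but-3-yn-1-yl)furan
Product: 8 (2E)-5-(furan-3-yl)-3-methylpent-2-en-1-ol, via alkenyldimethylalane 6 (not isolated), via lithium alkenylaluminate 7 (not isolated)
Conditions: Me3Al, Cp2ZrCl2 (cat.), CH2Cl2, 0 °C to rt; n-BuLi, THF–hexane, −78 to 0 °C; (CH2O)n, rt; 1 M HCl, 0 °C
Reagents that add atoms: trimethylaluminium C[Al](C)C; formaldehyde (as paraformaldehyde) C=O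
Why: Negishi carboalumination adds Me and Al syn with Al at the terminus, and the aluminate is hydroxymethylated with retention, which fixes the (E)-trisubstituted alkene.

Step 4
Reactants: 8 (2E)-5-(furan-3-yl)-3-methylpent-2-en-1-ol; 9 propanoyl chloride
Product: 10 (2E)-5-(furan-3-yl)-3-methylpent-2-en-1-yl propanoate
Conditions: Et3N, DMAP (cat.), CH2Cl2, 0 °C
Reagents that add atoms: none
Why: Routine O-acylation of a primary allylic alcohol.

Step 5
Reactants: 10 (2E)-5-(furan-3-yl)-3-methylpent-2-en-1-yl propanoate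
Product: 13 (2S,3R)-3-[2-(furan-3-yl)ethyl]-2,3-dimethylpent-4-enoic acid, via boron ketene acetal 11 (not isolated), via acyloxyborane 12 (not isolated)
Conditions: N,N′-[(1S,2S)-1,2-diphenylethane-1,2-diyl]bis[3,5-bis(trifluoromethyl)benzenesulfonamide], BBr3, CH2Cl2, rt, then vacuum; 10, i-Pr2NEt, CH2Cl2, −78 to −20 °C; aqueous work-up
Reagents that add atoms: none
Why: Enantioselective ester-enolate Claisen ([3,3], Ireland–Claisen type): soft enolisation gives the Z(O)-boron ketene acetal 11, which rearranges through a chair with the C17 methyl and the CH2CH2-furyl arm of the (E)-alkene both equatorial (this fixes C8 relative to C9), while the C2-symmetric diazaborolidine selects one of the two mirror-image chairs and sets the absolute configuration.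

Step 6
Reactants: 13 (2S,3R)-3-[2-(furan-3-yl)ethyl]-2,3-dimethylpent-4-enoic acid
Product: 14 (2S,3R)-3-[2-(furan-3-yl)ethyl]-2,3-dimethylpent-4-en-1-ol
Conditions: LiAlH4, Et2O, 0 °C to rt
Reagents that add atoms: none
Why: Hydride reduction of the acid through its carboxylate, which is not enolised, so C8 is not epimerised.

Step 7
Reactants: 14 (2S,3R)-3-[2-(furan-3-yl)ethyl]-2,3-dimethylpent-4-en-1-ol
Product: 15 3-[(3R,4S)-5-bromo-3-ethenyl-3,4-dimethylpentyl]furan
Conditions: CBr4, PPh3, CH2Cl2, 0 °C
Reagents that add atoms: tetrabromomethane BrC(Br)(Br)Br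
Why: Appel bromination under neutral conditions; the hindered primary bromide serves at once as leaving group for step 12 and as a robust masked form of C7 during steps 8–10.

Step 8
Reactants: 15 3-[(3R,4S)-5-bromo-3-ethenyl-3,4-dimethylpentyl]furan
Product: 17 (3R,4S)-5-bromo-3-[2-(furan-3-yl)ethyl]-3,4-dimethylpentan-1-ol, via B-alkyl-9-BBN 16 (not isolated)
Conditions: 9-BBN-H, THF, rt to 50 °C; 30% H2O2, aq. NaOAc, 0 °C to rt
Reagents that add atoms: hydrogen peroxide OO
Why: Anti-Markovnikov hydroboration–oxidation of the only alkene; the acetate buffer avoids alkoxide formation and therefore closure of the bromo alcohol to a tetrahydropyran.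

Step 9
Reactants: 17 (3R,4S)-5-bromo-3-[2-(furan-3-yl)ethyl]-3,4-dimethylpentan-1-ol
Product: 18 (3R,4S)-5-bromo-3-[2-(furan-3-yl)ethyl]-3,4-dimethylpentanal
Conditions: Dess–Martin periodinane, CH2Cl2, 0 °C to rt
Reagents that add atoms: none
Why: Mild oxidation of a primary alcohol that tolerates the furan and the alkyl bromide.

Step 10
Reactants: 18 (3R,4S)-5-bromo-3-[2-(furan-3-yl)ethyl]-3,4-dimethylpentanal
Product: 19 (4R,5S)-6-bromo-4-[2-(furan-3-yl)ethyl]-4,5-dimethylhex-1-ene
Conditions: Ph3PCH3Br, NaN(SiMe3)2, THF, −78 to 0 °C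
Reagents that add atoms: methyltriphenylphosphonium bromide C[P+](c1ccccc1)(c1ccccc1)c1ccccc1.[Br-]
Why: Wittig methylenation; the aldehyde reacts far faster than the β-branched bromide, and the product carries C10H2–C1H= in the form metathesis needs.

Step 11
Reactants: 20 trimethyl phosphonoacetate; 21 chloroacetone
Product: 23 methyl 2-(dimethoxyphosphoryl)-4-oxopentanoate, via sodium phosphonoacetate 22 (not isolated)
Conditions: NaH, THF, 0 °C; 21, Bu4NI (cat.), 0 °C to rt
Reagents that add atoms: none
Why: SN2 alkylation of a stabilised phosphonate carbanion by an α-halo ketone, which assembles C18, C4, C5, C19 and C6 in one reagent.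

Step 12
Reactants: 23 methyl 2-(dimethoxyphosphoryl)-4-oxopentanoate; 19 (4R,5S)-6-bromo-4-[2-(furan-3-yl)ethyl]-4,5-dimethylhex-1-ene
Product: 25 methyl (7R,8R)-2-(dimethoxyphosphoryl)-8-[2-(furan-3-yl)ethyl]-7,8-dimethyl-4-oxoundec-10-enoate (both epimers at the phosphonate carbon), via dilithium dianion 24 (not isolated)
Conditions: LiN(i-Pr)2 (2.1 equiv), THF, −78 to −30 °C; 19, DMPU, Bu4NI (cat.), −30 °C to rt; AcOH quench
Reagents that add atoms: none
Why: Dianion alkylation: the first base equivalent removes the C4 proton and the second can then only enolise the ketone at its methyl group (C6), because C5 adjoins the C4 anion, and this more basic terminal enolate alone is alkylated to form C6–C7.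

Step 13
Reactants: 25 methyl (7R,8R)-2-(dimethoxyphosphoryl)-8-[2-(furan-3-yl)ethyl]-7,8-dimethyl-4-oxoundec-10-enoate; 26 acrolein
Product: 27 methyl (2E)-2-{(5R,6R)-6-[2-(furan-3-yl)ethyl]-5,6-dimethyl-2-oxonon-8-en-1-yl}penta-2,4-dienoate
Conditions: LiCl, i-Pr2NEt, MeCN, 0 °C to rt
Reagents that add atoms: none
Why: Horner–Wadsworth–Emmons olefination under Masamune–Roush conditions; an α-substituted phosphonoacetate places the new vinyl carbon C2 trans to CO2Me (cis to C5), and the weak base leaves the acidic C5H2 in place.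

Step 14
Reactants: 27 methyl (2E)-2-{(5R,6R)-6-[2-(furan-3-yl)ethyl]-5,6-dimethyl-2-oxonon-8-en-1-yl}penta-2,4-dienoate
Product: 28 methyl (1E,3Z,6R,7R)-6-[2-(furan-3-yl)ethyl]-6,7-dimethyl-10-oxocycloundeca-1,3-diene-1-carboxylate
Conditions: Ru(NO3)(=CH-C6H4-2-O-i-Pr)(C22H29N2) (cyclometalated 1-adamantyl-3-mesitylimidazolidin-2-ylidene ruthenium nitrate catalyst), ClCH2CH2Cl, 1 mM, 40 °C, static vacuum
Reagents that add atoms: none
Why: Ring-closing metathesis between the allyl terminus and the terminal vinyl of the (E)-1,3-diene; the electron-poor trisubstituted C3=C4 is inert, and the side-bound metallacycle of the cyclometalated catalyst delivers the Z-C1=C2 bond under kinetic control.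

Step 15
Reactants: 28 methyl (1E,3Z,6R,7R)-6-[2-(furan-3-yl)ethyl]-6,7-dimethyl-10-oxocycloundeca-1,3-diene-1-carboxylate
Product: 29 methyl (1E,3Z,6R,7R)-11-diazo-6-[2-(furan-3-yl)ethyl]-6,7-dimethyl-10-oxocycloundeca-1,3-diene-1-carboxylate
Conditions: 4-acetamidobenzenesulfonyl azide, DBU, MeCN, 0 °C; used at once
Reagents that add atoms: 4-acetamidobenzenesulfonyl azide CC(=O)Nc1ccc(cc1)S(=O)(=O)N=[N+]=[N-]
Why: Regitz diazo transfer, as used to make vinyl diazo carbonyl compounds from β,γ-unsaturated carbonyl compounds; C5H2 is the only doubly activated methylene (α to the ketone and allylic to the dienoate), so C6 is not touched.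

Step 16
Reactants: 29 methyl (1E,3Z,6R,7R)-11-diazo-6-[2-(furan-3-yl)ethyl]-6,7-dimethyl-10-oxocycloundeca-1,3-diene-1-carboxylate
Product: 32 methyl (1E,3Z,6R,7R,10Z)-10-[(acetyloxy)methylidene]-6-[2-(furan-3-yl)ethyl]-6,7-dimethylcyclodeca-1,3-diene-1-carboxylate, via ketene 30 (not isolated), via lithium enolate 31 (not isolated)
Conditions: hν (450 nm LED), toluene, −78 °C; LiBH(s-Bu)3 (1.0 equiv, THF), −78 °C; Ac2O, −78 to 0 °C
Reagents that add atoms: acetic anhydride CC(=O)OC(C)=O
Why: Proposed new method: visible-light excitation of the α-diazo ketone expels N2 while the C19–C6 σ bond migrates to the electron-deficient C5 (Wolff rearrangement), so that C19 leaves the eleven-membered ring as the ketene carbon of 30 and the new C5–C6 bond closes the ten-membered ring, after which LiBH(s-Bu)3 adds hydride to C19 and Ac2O acylates enolate 31 on oxygen. The closest known reaction types are the photochemical Wolff ring contraction of cyclic α-diazo ketones, the Wolff shift of α-aryl α-diazo ketones to disubstituted ketenes, and the addition of organolithium reagents to unsymmetrical ketenes followed by acetylation; what is new is the α-alkenyl diazo ketone in a medium ring and the hydride capture in the same flask. The ring is closed by a 1,2-carbon shift through a three-centre transition state (contraction from eleven to ten members) and not by an end-to-end cyclisation, so it needs no high dilution and is driven by loss of N2. No stereocentre is formed and C8 and C9 are untouched; the new stereo-element is the C5=C19 double bond, set because a nucleophile attacks a ketene in the plane of the C5 substituents and the bulky borohydride passes the slim C6H2 rather than C4 with its ester, which leaves O cis to C4 (Z), a geometry retained on O-acetylation. The Wolff shift must outrun cyclopropene formation, 1,5-closure to a pyrazole and transannular cyclopropanation: C4 bears no hydrogen, so no 1,2-H shift is available, the ring twists C4=C3 out of conjugation with C5, and −78 °C with 450 nm light, absorbed only by the diazo chromophore, spares the Z-alkene. Hydride must also choose the ketene over the dienoate, which the far higher electrophilicity of the ketene at −78 °C and the single equivalent of hydride should secure, while 6π closure of the dienylketene is barred because it would build a [5]metacyclophane-type bridged ring.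

**Compound list**
1 | 1-(trimethylsilyl)propyne | CC#C[Si](C)(C)C | starting material
2 | 3-(bromomethyl)furan | BrCc1ccoc1 | starting material
3 | 3-lithio-1-(trimethylsilyl)propyne | [Li]CC#C[Si](C)(C)C | intermediate
4 | [4-(furan-3-yl)but-1-yn-1-yl]trimethylsilane | C[Si](C)(C)C#CCCc1ccoc1 | intermediate
5 | 3-(but-3-yn-1-yl)furan | C#CCCc1ccoc1 | intermediate
6 | [(1E)-4-(furan-3-yl)-2-methylbut-1-en-1-yl]dimethylalane | C[Al](C)/C=C(\C)CCc1ccoc1 | intermediate
7 | lithium butyl[(1E)-4-(furan-3-yl)-2-methylbut-1-en-1-yl]dimethylaluminate | [Li+].CCCC[Al-](C)(C)/C=C(\C)CCc1ccoc1 | intermediate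
8 | (2E)-5-(furan-3-yl)-3-methylpent-2-en-1-ol | OC/C=C(\C)CCc1ccoc1 | intermediate
9 | propanoyl chloride | CCC(=O)Cl | starting material
10 | (2E)-5-(furan-3-yl)-3-methylpent-2-en-1-yl propanoate | CCC(=O)OC/C=C(\C)CCc1ccoc1 | intermediate
11 | Z(O)-boron ketene acetal of 10, O-bound to the (4S,5S)-4,5-diphenyl-1,3-bis{[3,5-bis(trifluoromethyl)phenyl]sulfonyl}-1,3,2-diazaborolidin-2-yl group | C/C=C(\OB1N(S(=O)(=O)c2cc(cc(c2)C(F)(F)F)C(F)(F)F)[C@@H](c2ccccc2)[C@H](c2ccccc2)N1S(=O)(=O)c1cc(cc(c1)C(F)(F)F)C(F)(F)F)OC/C=C(\C)CCc1ccoc1 | intermediate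
12 | acyloxyborane of acid 13 with the same diazaborolidinyl group | C=C[C@@](C)(CCc1ccoc1)[C@H](C)C(=O)OB1N(S(=O)(=O)c2cc(cc(c2)C(F)(F)F)C(F)(F)F)[C@@H](c2ccccc2)[C@H](c2ccccc2)N1S(=O)(=O)c1cc(cc(c1)C(F)(F)F)C(F)(F)F | intermediate
13 | (2S,3R)-3-[2-(furan-3-yl)ethyl]-2,3-dimethylpent-4-enoic acid | C=C[C@@](C)(CCc1ccoc1)[C@H](C)C(=O)O | intermediate
14 | (2S,3R)-3-[2-(furan-3-yl)ethyl]-2,3-dimethylpent-4-en-1-ol | C=C[C@@](C)(CCc1ccoc1)[C@H](C)CO | intermediate
15 | 3-[(3R,4S)-5-bromo-3-ethenyl-3,4-dimethylpentyl]furan | C=C[C@@](C)(CCc1ccoc1)[C@H](C)CBr | intermediate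
16 | 9-{(3S,4S)-5-bromo-3-[2-(furan-3-yl)ethyl]-3,4-dimethylpentyl}-9-borabicyclo[3.3.1]nonane | B1(CC[C@@](C)(CCc2ccoc2)[C@H](C)CBr)C2CCCC1CCC2 | intermediate
17 | (3R,4S)-5-bromo-3-[2-(furan-3-yl)ethyl]-3,4-dimethylpentan-1-ol | OCC[C@@](C)(CCc1ccoc1)[C@H](C)CBr | intermediate
18 | (3R,4S)-5-bromo-3-[2-(furan-3-yl)ethyl]-3,4-dimethylpentanal | O=CC[C@@](C)(CCc1ccoc1)[C@H](C)CBr | intermediate
19 | (4R,5S)-6-bromo-4-[2-(furan-3-yl)ethyl]-4,5-dimethylhex-1-ene | C=CC[C@@](C)(CCc1ccoc1)[C@H](C)CBr | intermediate
20 | trimethyl phosphonoacetate | COC(=O)CP(=O)(OC)OC | starting material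
21 | chloroacetone | CC(=O)CCl | starting material
22 | sodium salt of trimethyl phosphonoacetate | [Na+].COC(=O)[CH-]P(=O)(OC)OC | intermediate
23 | methyl 2-(dimethoxyphosphoryl)-4-oxopentanoate (racemic) | COC(=O)C(CC(C)=O)P(=O)(OC)OC | intermediate
24 | dilithium dianion of 23 (C4 carbanion and terminal ketone enolate) | [Li+].[Li+].C=C([O-])C[C-](C(=O)OC)P(=O)(OC)OC | intermediate
25 | methyl (7R,8R)-2-(dimethoxyphosphoryl)-8-[2-(furan-3-yl)ethyl]-7,8-dimethyl-4-oxoundec-10-enoate (epimers at C2) | C=CC[C@@](C)(CCc1ccoc1)[C@H](C)CCC(=O)CC(C(=O)OC)P(=O)(OC)OC | intermediate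
26 | acrolein | C=CC=O | starting material
27 | methyl (2E)-2-{(5R,6R)-6-[2-(furan-3-yl)ethyl]-5,6-dimethyl-2-oxonon-8-en-1-yl}penta-2,4-dienoate | C=CC[C@@](C)(CCc1ccoc1)[C@H](C)CCC(=O)C/C(C(=O)OC)=C\C=C | intermediate
28 | methyl (1E,3Z,6R,7R)-6-[2-(furan-3-yl)ethyl]-6,7-dimethyl-10-oxocycloundeca-1,3-diene-1-carboxylate | COC(=O)/C1=C/C=C\C[C@@](C)(CCc2ccoc2)[C@H](C)CCC(=O)C1 | intermediate
29 | methyl (1E,3Z,6R,7R)-11-diazo-6-[2-(furan-3-yl)ethyl]-6,7-dimethyl-10-oxocycloundeca-1,3-diene-1-carboxylate | COC(=O)/C1=C/C=C\C[C@@](C)(CCc2ccoc2)[C@H](C)CCC(=O)C1=[N+]=[N-] | intermediate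
30 | methyl (1E,3Z,6R,7R)-6-[2-(furan-3-yl)ethyl]-6,7-dimethyl-10-(oxomethylidene)cyclodeca-1,3-diene-1-carboxylate (ketene) | COC(=O)/C1=C/C=C\C[C@@](C)(CCc2ccoc2)[C@H](C)CCC1=C=O | intermediate
31 | lithium (Z)-enolate of the C19 aldehyde (O cis to C4) | [Li+].COC(=O)/C1=C/C=C\C[C@@](C)(CCc2ccoc2)[C@H](C)CC\C1=C\[O-] | intermediate
32 | methyl (1E,3Z,6R,7R,10Z)-10-[(acetyloxy)methylidene]-6-[2-(furan-3-yl)ethyl]-6,7-dimethylcyclodeca-1,3-diene-1-carboxylate | COC(=O)/C1=C/C=C\C[C@@](C)(CCc2ccoc2)[C@H](C)CC\C1=C\OC(C)=O | target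

Total step count: 16. Longest linear sequence: 15 (steps 1–10 and 12–16).

**Steps most likely to fail**

1. Step 16.
 - What may go wrong: the excited vinyl diazo unit or its carbene may be diverted into cyclopropene formation or transannular cyclopropanation. The diazo compound may close thermally to a pyrazole before irradiation. Hydride delivery may lose its side selectivity.
 - Fallback: it sets out from 29 and comes back at 32, keeps the C6 shift from C19 to C5, and makes it ionic and carbene-free.
 - One equivalent of HBr (Et2O, −78 °C) converts 29 into the α-bromo ketone F1.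
 - AgOTf in aqueous THF buffered with 2,6-di-tert-butylpyridine then induces the silver-assisted quasi-Favorskii (semibenzilic) shift from the hydrated carbonyl, giving the ring-contracted acid F2. The non-basic medium avoids the cyclopropanone pathway, which would leave C19 on C6.
 - Oxalyl chloride with catalytic DMF gives the acid chloride F3, and LiAlH(O-t-Bu)3 at −78 °C gives the aldehyde F4.
 - Soft enolisation with MgBr2·OEt2 and i-Pr2NEt follows, in which magnesium bridges the aldehyde oxygen and the C18 carbonyl oxygen and so holds O cis to C4; Ac2O then gives 32.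

2. Step 14.
 - What may go wrong: oligomerisation may compete with closure of the eleven-membered ring. Kinetic Z control may erode through secondary metathesis. The catalyst may be tied up as a vinyl alkylidene of the diene.
 - Fallback: it sets out from 18 and comes back at 28, sets C1=C2 before ring closure, and closes the ring at C3=C4.
 - Still–Gennari olefination [(CF3CH2O)2P(O)CH2CO2Me, KN(SiMe3)2, 18-crown-6, THF, −78 °C] gives the (Z)-enoate F5.
 - i-Bu2AlH gives the (Z)-allylic alcohol F6, and TBSCl with imidazole gives the silyl ether F7.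
 - Alkylation of dianion 24 as in step 12 gives the keto phosphonate F8.
 - Bu4NF buffered with AcOH frees the alcohol F9, and MnO2 gives the (Z)-enal F10.
 - LiCl and i-Pr2NEt in MeCN at high dilution close the ring by an intramolecular HWE reaction to 28.

3. Step 12.
 - What may go wrong: substitution at the β-branched bromide may be slow, which would give the dianion time for proton transfer, O-alkylation and self-condensation.
 - Fallback: it sets out from 19 and comes back at 25, and forms C19–C5 by acyl-anion chemistry.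
 - Acetaldehyde N,N-dimethylhydrazone is deprotonated with LiN(i-Pr)2 to the much more nucleophilic lithium azaenolate F11.
 - Alkylation of F11 by 19 gives the hydrazone F12, and aqueous oxalic acid frees the aldehyde F13.
 - A thiazolium-catalysed Stetter reaction (3-benzyl-5-(2-hydroxyethyl)-4-methylthiazolium chloride, Et3N, dioxane, 70 °C) adds F13 to commercial methyl 2-(dimethoxyphosphoryl)acrylate and gives 25.

**Further compounds**
F1 | step 16 | α-bromo ketone: 28 with Br on C5 (both epimers) | COC(=O)/C1=C/C=C\C[C@@](C)(CCc2ccoc2)[C@H](C)CCC(=O)C1Br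
F2 | step 16 | ring-contracted acid: ten-membered ring with C5H–C19O2H (both epimers at C5) | COC(=O)/C1=C/C=C\C[C@@](C)(CCc2ccoc2)[C@H](C)CCC1C(=O)O
F3 | step 16 | acid chloride of F2 | COC(=O)/C1=C/C=C\C[C@@](C)(CCc2ccoc2)[C@H](C)CCC1C(=O)Cl
F4 | step 16 | aldehyde: ten-membered ring with C5H–C19HO (both epimers at C5) | COC(=O)/C1=C/C=C\C[C@@](C)(CCc2ccoc2)[C@H](C)CCC1C=O
F5 | step 14 | methyl (2Z,5R,6S)-7-bromo-5-[2-(furan-3-yl)ethyl]-5,6-dimethylhept-2-enoate | COC(=O)/C=C\C[C@@](C)(CCc1ccoc1)[C@H](C)CBr
F6 | step 14 | (2Z,5R,6S)-7-bromo-5-[2-(furan-3-yl)ethyl]-5,6-dimethylhept-2-en-1-ol | OC/C=C\C[C@@](C)(CCc1ccoc1)[C@H](C)CBr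
F7 | step 14 | tert-butyldimethylsilyl ether of F6 | CC(C)(C)[Si](C)(C)OC/C=C\C[C@@](C)(CCc1ccoc1)[C@H](C)CBr
F8 | step 14 | keto phosphonate from F7 and 24 (silyl ether retained, epimers at the phosphonate carbon) | CC(C)(C)[Si](C)(C)OC/C=C\C[C@@](C)(CCc1ccoc1)[C@H](C)CCC(=O)CC(C(=O)OC)P(=O)(OC)OC
F9 | step 14 | (Z)-allylic alcohol from F8 | OC/C=C\C[C@@](C)(CCc1ccoc1)[C@H](C)CCC(=O)CC(C(=O)OC)P(=O)(OC)OC
F10 | step 14 | (Z)-enal from F9 | O=C/C=C\C[C@@](C)(CCc1ccoc1)[C@H](C)CCC(=O)CC(C(=O)OC)P(=O)(OC)OC
F11 | step 12 | lithium azaenolate of acetaldehyde N,N-dimethylhydrazone | [Li+].[CH2-]C=NN(C)C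
F12 | step 12 | N,N-dimethylhydrazone of (4R,5R)-5-[2-(furan-3-yl)ethyl]-4,5-dimethyloct-7-enal | C=CC[C@@](C)(CCc1ccoc1)[C@H](C)CCC=NN(C)C
F13 | step 12 | (4R,5R)-5-[2-(furan-3-yl)ethyl]-4,5-dimethyloct-7-enal | C=CC[C@@](C)(CCc1ccoc1)[C@H](C)CCC=O
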